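## The problem

The target 17 is an isoflavone, a chromen-4-one (rings A and C) that carries ring B on C3, with free hydroxyls at C5, C7 and C4', a single methyl ether at C2' and three 3-methylbut-2-enyl (prenyl) groups at C6, C8 and C3'. It has no stereocentre, so the task is one of connectivity and regiochemistry only. Each prenyl group sits on a carbon flanked by two oxygen-bearing carbons, so direct C-prenylation of a polyphenol would compete with O-alkylation, over-alkylation and attack at the wrong positions, and the one methyl ether must be told apart from three phenols. The prenyl alkenes are the fragile part: beside a phenol they close to 2,2-dimethylchromans under acid, they are attacked by electrophilic oxidants and they are saturated by hydrogenation, while the chromone C2 is open to hot hydroxide. The key step is possible because ring B is bound to C3 through C1', which carries an ortho-methoxy group (C2') and a para-oxygen substituent (C4'). Such an aryl group shifts readily to a neighbouring cationic carbon, so the C3–C1' bond can come from a 1,2-aryl shift in a chalcone, and the ring A phenol that becomes O1 sits ortho to the C4 carbonyl, placed to close ring C onto C2 afterwards. Ring A is a symmetrical phloroglucinol unit, so C6 and C8 are equivalent before ring C exists and can be marked together.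

## Retrosynthesis

**17 to 16, then 16 to 14 and 15.** The three phenols are masked as methoxymethyl (MOM) ethers in 16, and the three aryl–CH2 bonds at C6, C8 and C3' are cut to the tribromide 14 and prenylboronic acid pinacol ester 15. The prenyl groups are placed last because the trisubstituted alkenes would survive neither the thallium oxidant of the key step nor the Lewis acid used for debenzylation. Against direct C-prenylation or Claisen routes, three bromine atoms fix the positions without ambiguity. The forward reaction must couple three doubly ortho-substituted aryl bromides and deliver the linear allyl isomer each time.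

**14 to 13 to 12.** This is a protecting-group exchange with no change in the skeleton. Benzyl ethers are wanted for the key step, because they are inert to the thallium oxidant, to the nitric acid it releases and to hot methanolic acid. They cannot be removed once prenyl groups are present, since hydrogenolysis saturates the alkenes and BCl3 cyclises them. The exchange to MOM is therefore made at the tribromide stage: 12 is debenzylated to the triphenol 13 with BCl3, which leaves the C–Br bonds and the C2' methyl ether intact where hydrogenolysis would not, and 13 is converted to 14.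

**12 to 10 (through 11).** The O1–C2 and C3–C1' bonds are cut, which returns ring B to the neighbouring carbon and opens ring C to the 2'-hydroxychalcone 10. A deoxybenzoin route would need a Friedel–Crafts acylation of a brominated phloroglucinol followed by a one-carbon insertion. A Suzuki coupling at C3–C1' would have to tell a C3 halide from three aryl bromides. The chalcone needs only an aldol condensation of two simple aromatic pieces. The forward step must oxidise the enone, make ring B migrate in preference to attack by the phenol oxygen, and then close ring C from the acetal 11.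

**10 to 4 and 9.** The Cα=Cβ bond of the chalcone is cut by a Claisen–Schmidt disconnection into the acetophenone 4 and the aldehyde 9. This is the most convergent cut and divides the molecule into a ring A half and a ring B half of similar size. The condensation must tolerate a ketone flanked by two ortho substituents.

**4 to 3 to 1 and 2.** The two C–Br bonds are cut back to the dibenzyl ether 3, whose only free ring positions are the two that become C6 and C8. The two benzyl ethers are cut back to 2,4,6-trihydroxyacetophenone 1 and two equivalents of benzyl bromide 2. The chelated hydroxyl is left free and later becomes O1.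

**9 to 8 to 7 to 5 (through 6).** The methyl ether, the benzyl ether and the formyl group are removed in turn, leading to 2-bromoresorcinol 5. Starting from 5 puts the bromine between the two oxygens from the outset, whereas bromination after the formylation would go mainly to the other position ortho to the 4-hydroxyl. The two hydroxyls of 7 are differentiated by the hydrogen bond of the 2-hydroxyl to the aldehyde. Formylation passes through the iminium salt 6.

## Roads not taken

Alternative 1: The cut is at C4a–C4 and C4–C3. A carbonylative Suzuki–Miyaura coupling would join the ring A iodide A2 and the ring B β-methoxyvinylboronate A3 through an inserted carbonyl group to give the β-methoxy enone A1. Acid would then remove the MOM groups and close O1–C2 with loss of the enol methoxy group.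
- Merits: the route is highly convergent, all three prenyl groups are in place before the key step, no thallium is used, and A1 is a single operation from the target. In these respects it is better than the chosen plan.
- Weak points: A2 is a hexasubstituted aryl iodide with the iodine between two alkoxy groups. The derived acylpalladium species would have to transmetalate with a hindered 1,1-disubstituted enol-ether boronate. Direct coupling without carbonyl insertion and protodeboronation of A3 are likely competitors. Both A2 and A3 need their own regioselective prenylations and multi-step preparations, and A3 belongs to a class with little preparative background.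
- Comparison: the chosen plan has more steps after the key step and a toxic oxidant. Against that, every one of its steps is of an established type, and its regiochemistry is settled by simple electrophilic bromination.

Alternative 2: The cut is inside ring A. Heating the cyclobutenone A5 with the siloxyalkyne A6 would give, by vinylketene formation, [2+2] cycloaddition, ring opening and 6π closure, the pentasubstituted phenol A4 with both prenyl groups and three differentiated oxygens.
- Merits: the ring A regiochemistry is programmed by the reactants, and no aryl halide or palladium step is needed for C6 and C8. Here it is cleaner than a double coupling.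
- Weak points: ring A is the easy, symmetrical part of the target, and the chosen plan marks C6 and C8 in one bromination. A4 leaves the whole isoflavone still to be built (acylation at its last free carbon, then C3–C1' and C2) on a substrate with two acid-sensitive prenyl groups and a labile silyl ether. A5 and A6 each need several steps. The vinylketene may also be trapped by its own prenyl alkene.
- Comparison: the route is longer overall and solves neither the ring B prenyl group nor the core. The chosen plan must set a threefold coupling against this.

Alternative 3: The cut is inside ring B. Heating the chromon-3-yl cyclobutenone A8 with the methoxyalkyne A9 would close ring B as the free C4' phenol, with the C2' methoxy and C3' prenyl groups in place, to give A7, the 5,7-bis(methoxymethyl) ether of the target.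
- Merits: ring B arises in one step with predictable regiochemistry, since the alkyne carbon bearing the prenyl group ends ortho to the new hydroxyl and the methoxy carbon meta to it. A7 is one deprotection from the target.
- Weak points: A8 is a cyclobutenone without a substituent at its 3-position, a type that polymerises easily and is hard to prepare. It would have to be attached to a chromone that already carries both ring A prenyl groups, so the ring A prenylation problem remains. A9 is a sensitive alkynyl ether. The thermal step exposes three alkenes and the chromone C2=C3 bond to a ketene.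
- Comparison: the key step is more elegant for ring B than three steps from 2-bromoresorcinol 5, but the substrate for it is the longest to reach. The chosen plan forms the same ring B pattern from cheap aromatic material and carries the risk in one well-known rearrangement.

Key step: step 7

Remark on the chemistry: the target has no stereocentre. Intermediate 11 and the fallback compounds F2 and F3 are racemic; F2 is drawn as one enantiomer of the trans racemate.

## Route

Step 1
Reactants: 1 2,4,6-trihydroxyacetophenone; 2 benzyl bromide
Product: 3 1-[2,4-bis(benzyloxy)-6-hydroxyphenyl]ethanone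
Conditions: BnBr (2.1 equiv), K2CO3 (2.2 equiv), DMF, 0 °C to rt
Reagents that add atoms: benzyl bromide (second equivalent of 2) BrCc1ccccc1
Why: Twofold Williamson etherification that consumes two equivalents of 2; the para hydroxyl and one ortho hydroxyl react, while the remaining ortho hydroxyl is hydrogen-bonded to the acetyl carbonyl and stays free, as is usual for phloroacetophenone.

Step 2
Reactants: 3 1-[2,4-bis(benzyloxy)-6-hydroxyphenyl]ethanone
Product: 4 1-[2,4-bis(benzyloxy)-3,5-dibromo-6-hydroxyphenyl]ethanone
Conditions: NBS (2.1 equiv), DMF, 0 °C to rt
Reagents that add atoms: N-bromosuccinimide O=C1CCC(=O)N1Br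
Why: Twofold electrophilic aromatic bromination; the only two free positions of the phloroglucinol ring are each activated by three oxygen donors, whereas the benzyl rings and the acetyl methyl group are far less reactive under neutral conditions.

Step 3
Reactants: 5 2-bromoresorcinol
Product: 7 3-bromo-2,4-dihydroxybenzaldehyde, via iminium chloride 6 (not isolated)
Conditions: POCl3, DMF, MeCN, −15 °C to rt; then H2O, 50 °C
Reagents that add atoms: N,N-dimethylformamide CN(C)C=O; water O
Why: Vilsmeier–Haack formylation; the chloroiminium ion attacks the position para to one hydroxyl and ortho to the other, which is the only activated type of position in 5, and water hydrolyses the iminium salt 6 to the aldehyde.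

Step 4
Reactants: 7 3-bromo-2,4-dihydroxybenzaldehyde; 2 benzyl bromide
Product: 8 4-(benzyloxy)-3-bromo-2-hydroxybenzaldehyde
Conditions: BnBr (1.05 equiv), NaHCO3, MeCN, 80 °C
Reagents that add atoms: none
Why: Regioselective Williamson etherification; the weak base ionises the more acidic 4-hydroxyl para to the aldehyde, while the 2-hydroxyl is held in a hydrogen bond to the carbonyl, as with other 2,4-dihydroxyaryl aldehydes.

Step 5
Reactants: 8 4-(benzyloxy)-3-bromo-2-hydroxybenzaldehyde
Product: 9 4-(benzyloxy)-3-bromo-2-methoxybenzaldehyde
Conditions: MeI, K2CO3, DMF, rt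
Reagents that add atoms: iodomethane CI
Why: O-Methylation of the remaining chelated phenol with a small electrophile in a dipolar aprotic solvent; this sets the single methyl ether of the target.

Step 6
Reactants: 4 1-[2,4-bis(benzyloxy)-3,5-dibromo-6-hydroxyphenyl]ethanone; 9 4-(benzyloxy)-3-bromo-2-methoxybenzaldehyde
Product: 10 (E)-1-[2,4-bis(benzyloxy)-3,5-dibromo-6-hydroxyphenyl]-3-[4-(benzyloxy)-3-bromo-2-methoxyphenyl]prop-2-en-1-one
Conditions: KOH (50% aq.), EtOH/THF, rt; then 1 M HCl
Reagents that add atoms: none
Why: Claisen–Schmidt condensation of the phenoxide–enolate of 4 with the non-enolisable aldehyde 9, followed by E1cB dehydration to the conjugated (E)-enone; 2'-hydroxy-4',6'-dialkoxyacetophenones are standard substrates for this reaction.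

Step 7
Reactants: 10 (E)-1-[2,4-bis(benzyloxy)-3,5-dibromo-6-hydroxyphenyl]-3-[4-(benzyloxy)-3-bromo-2-methoxyphenyl]prop-2-en-1-one
Product: 12 5,7-bis(benzyloxy)-3-[4-(benzyloxy)-3-bromo-2-methoxyphenyl]-6,8-dibromochromen-4-one, via dimethyl acetal 11 (not isolated)
Conditions: Tl(NO3)3·3H2O (1.2 equiv), MeOH/HC(OMe)3/CH2Cl2, rt; then 10% aq. HCl, MeOH/THF, 60 °C
Reagents that add atoms: none
Why: Tl(NO3)3 adds across the enone in methanol (oxythallation), with methoxide on the benzylic β-carbon and thallium on the α-carbon. As the C–Tl bond ionises and trivalent thallium leaves as monovalent thallium, ring B shifts from Cβ to Cα through a bridged phenonium ion, forming the C3–C1' bond, and the methoxy-stabilised cation left at Cβ takes up methanol to give the acetal 11. The closest known reaction type is the Tl(NO3)3-mediated oxidative rearrangement of 2'-hydroxychalcones to isoflavones, which trivalent iodine reagents such as PhI(OAc)2 also bring about. On warming with HCl, 11 ionises to an oxocarbenium ion, the ring A phenol adds to it in a six-membered exo-trig closure that forms O1–C2 and ring C, and loss of the second methanol gives the chromone, so the two methoxy groups of 11 come from the solvent and leave again. No stereocentre is created, since the racemic centre of 11 becomes the sp2 carbon C3. The step needs aryl migration to be faster than attack of the phenol oxygen (aurone or flavone formation). The para-benzyloxy and ortho-methoxy groups on the migrating carbon stabilise the phenonium ion, the hydrogen-bonded, bromine-flanked phenol is a poor nucleophile, and the methanol–orthoformate medium traps the rearranged cation as the acetal. Benzyl ethers and aryl bromides are inert to the oxidant, which is why bromine and not prenyl occupies C6, C8 and C3' at this stage.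

Step 8
Reactants: 12 5,7-bis(benzyloxy)-3-[4-(benzyloxy)-3-bromo-2-methoxyphenyl]-6,8-dibromochromen-4-one
Product: 13 6,8-dibromo-3-(3-bromo-4-hydroxy-2-methoxyphenyl)-5,7-dihydroxychromen-4-one
Conditions: BCl3 (1 M in CH2Cl2, excess), C6HMe5, CH2Cl2, −78 to −20 °C; MeOH quench
Reagents that add atoms: none
Why: Lewis acid cleavage of aryl benzyl ethers with pentamethylbenzene as a non-basic benzyl cation scavenger; at low temperature the C–Br bonds and the non-chelated C2' methyl ether are left intact, which hydrogenolysis would not guarantee.

Step 9
Reactants: 13 6,8-dibromo-3-(3-bromo-4-hydroxy-2-methoxyphenyl)-5,7-dihydroxychromen-4-one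
Product: 14 6,8-dibromo-3-[3-bromo-2-methoxy-4-(methoxymethoxy)phenyl]-5,7-bis(methoxymethoxy)chromen-4-one
Conditions: NaH (4 equiv), MOMCl (4 equiv), DMF, 0 °C to rt
Reagents that add atoms: chloromethyl methyl ether COCCl
Why: Threefold O-alkylation of the sodium phenoxides with a small, highly reactive electrophile; the strong non-nucleophilic base is needed to ionise the chelated C5 hydroxyl and does not attack the chromone.

Step 10
Reactants: 14 6,8-dibromo-3-[3-bromo-2-methoxy-4-(methoxymethoxy)phenyl]-5,7-bis(methoxymethoxy)chromen-4-one; 15 prenylboronic acid pinacol ester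
Product: 16 3-[2-methoxy-4-(methoxymethoxy)-3-(3-methylbut-2-enyl)phenyl]-5,7-bis(methoxymethoxy)-6,8-bis(3-methylbut-2-enyl)chromen-4-one
Conditions: 15 (6 equiv), PdCl2(dppf)·CH2Cl2 (15 mol %), Cs2CO3, 1,4-dioxane/H2O (9:1), 90 °C
Reagents that add atoms: prenylboronic acid pinacol ester (second and third equivalents of 15) CC(C)=CCB1OC(C)(C)C(C)(C)O1
Why: Threefold Suzuki–Miyaura coupling of aryl bromides with an allylic boronate, a known way to prenylate halogenated flavonoids; after transmetalation the allyl group equilibrates on palladium, and reductive elimination from the primary carbon is favoured because the two ortho substituents on each aryl group disfavour the tertiary terminus, giving the linear prenyl isomer.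

Step 11
Reactants: 16 3-[2-methoxy-4-(methoxymethoxy)-3-(3-methylbut-2-enyl)phenyl]-5,7-bis(methoxymethoxy)-6,8-bis(3-methylbut-2-enyl)chromen-4-one
Product: 17 5,7-dihydroxy-3-[4-hydroxy-2-methoxy-3-(3-methylbut-2-enyl)phenyl]-6,8-bis(3-methylbut-2-enyl)chromen-4-one
Conditions: 3 M aq. HCl, MeOH/THF, 50 °C, short reaction time
Reagents that add atoms: none
Why: Acid-catalysed acetal exchange transfers the methoxymethyl groups to methanol; dilute acid and moderate temperature are the usual conditions for freeing prenylated flavonoid phenols without cyclisation, and the methyl ether is untouched.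

## Compound list

1 | 2,4,6-trihydroxyacetophenone | CC(=O)c1c(O)cc(O)cc1O | starting material
2 | benzyl bromide | BrCc1ccccc1 | starting material
3 | 1-[2,4-bis(benzyloxy)-6-hydroxyphenyl]ethanone | CC(=O)c1c(O)cc(OCc2ccccc2)cc1OCc1ccccc1 | intermediate
4 | 1-[2,4-bis(benzyloxy)-3,5-dibromo-6-hydroxyphenyl]ethanone | CC(=O)c1c(O)c(Br)c(OCc2ccccc2)c(Br)c1OCc1ccccc1 | intermediate
5 | 2-bromoresorcinol | Oc1cccc(O)c1Br | starting material
6 | N-[(3-bromo-2,4-dihydroxyphenyl)methylidene]-N-methylmethanaminium chloride | C[N+](C)=Cc1ccc(O)c(Br)c1O.[Cl-] | intermediate
7 | 3-bromo-2,4-dihydroxybenzaldehyde | O=Cc1ccc(O)c(Br)c1O | intermediate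
8 | 4-(benzyloxy)-3-bromo-2-hydroxybenzaldehyde | O=Cc1ccc(OCc2ccccc2)c(Br)c1O | intermediate
9 | 4-(benzyloxy)-3-bromo-2-methoxybenzaldehyde | COc1c(C=O)ccc(OCc2ccccc2)c1Br | intermediate
10 | (E)-1-[2,4-bis(benzyloxy)-3,5-dibromo-6-hydroxyphenyl]-3-[4-(benzyloxy)-3-bromo-2-methoxyphenyl]prop-2-en-1-one | O=C(/C=C/c1ccc(OCc2ccccc2)c(Br)c1OC)c1c(O)c(Br)c(OCc2ccccc2)c(Br)c1OCc1ccccc1 | intermediate
11 | 1-[2,4-bis(benzyloxy)-3,5-dibromo-6-hydroxyphenyl]-2-[4-(benzyloxy)-3-bromo-2-methoxyphenyl]-3,3-dimethoxypropan-1-one (racemic) | COC(OC)C(C(=O)c1c(O)c(Br)c(OCc2ccccc2)c(Br)c1OCc1ccccc1)c1ccc(OCc2ccccc2)c(Br)c1OC | intermediate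
12 | 5,7-bis(benzyloxy)-3-[4-(benzyloxy)-3-bromo-2-methoxyphenyl]-6,8-dibromochromen-4-one | COc1c(-c2coc3c(Br)c(OCc4ccccc4)c(Br)c(OCc4ccccc4)c3c2=O)ccc(OCc2ccccc2)c1Br | intermediate
13 | 6,8-dibromo-3-(3-bromo-4-hydroxy-2-methoxyphenyl)-5,7-dihydroxychromen-4-one | COc1c(-c2coc3c(Br)c(O)c(Br)c(O)c3c2=O)ccc(O)c1Br | intermediate
14 | 6,8-dibromo-3-[3-bromo-2-methoxy-4-(methoxymethoxy)phenyl]-5,7-bis(methoxymethoxy)chromen-4-one | COCOc1ccc(-c2coc3c(Br)c(OCOC)c(Br)c(OCOC)c3c2=O)c(OC)c1Br | intermediate
15 | prenylboronic acid pinacol ester (4,4,5,5-tetramethyl-2-(3-methylbut-2-enyl)-1,3,2-dioxaborolane) | CC(C)=CCB1OC(C)(C)C(C)(C)O1 | starting material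
16 | 3-[2-methoxy-4-(methoxymethoxy)-3-(3-methylbut-2-enyl)phenyl]-5,7-bis(methoxymethoxy)-6,8-bis(3-methylbut-2-enyl)chromen-4-one | COCOc1ccc(-c2coc3c(CC=C(C)C)c(OCOC)c(CC=C(C)C)c(OCOC)c3c2=O)c(OC)c1CC=C(C)C | intermediate
17 | 5,7-dihydroxy-3-[4-hydroxy-2-methoxy-3-(3-methylbut-2-enyl)phenyl]-6,8-bis(3-methylbut-2-enyl)chromen-4-one | COc1c(-c2coc3c(CC=C(C)C)c(O)c(CC=C(C)C)c(O)c3c2=O)ccc(O)c1CC=C(C)C | target

## Step count and risks

Total: 11 steps. Longest linear sequence: 9 steps (steps 3, 4, 5, 6, 7, 8, 9, 10, 11 from 2-bromoresorcinol 5); the ring A branch contributes steps 1 and 2.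

**Step 7 (key step).**
- Risk: aryl migration may lose to closure by the phenol oxygen onto the thallated or cationic intermediate, or to simple addition of methanol. Oxythallation may also be slow, because the enone is twisted by the hexasubstituted ring A and the ring B bromine withdraws some electron density. Partial loss of the C5 benzyl ether in the acid stage is possible but harmless, since step 8 removes all benzyl groups.
- Fallback: a 1,2-acyl shift in a chalcone epoxide, which avoids thallium and moves the other group. The fallback sets out from 10. The free phenol is capped with MOMCl and NaH to give (E)-1-[2,4-bis(benzyloxy)-3,5-dibromo-6-(methoxymethoxy)phenyl]-3-[4-(benzyloxy)-3-bromo-2-methoxyphenyl]prop-2-en-1-one F1. Nucleophilic epoxidation with alkaline H2O2 (Weitz–Scheffer) gives the trans-epoxide [2,4-bis(benzyloxy)-3,5-dibromo-6-(methoxymethoxy)phenyl][3-[4-(benzyloxy)-3-bromo-2-methoxyphenyl]oxiran-2-yl]methanone F2. BF3·OEt2 in CH2Cl2 at low temperature opens the epoxide at the benzylic carbon, and the aroyl group migrates to give 2-[4-(benzyloxy)-3-bromo-2-methoxyphenyl]-3-[2,4-bis(benzyloxy)-3,5-dibromo-6-(methoxymethoxy)phenyl]-3-oxopropanal F3. Warm HCl in methanol removes the methoxymethyl group, and the phenol condenses with the aldehyde with loss of water. The fallback rejoins the route at 12.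

**Step 10.**
- Risk: coupling may stop short of three-fold at the hindered, electron-rich C–Br bonds, with protodebromination in its place. Reductive elimination from the tertiary allyl terminus would give 1,1-dimethylallyl isomers. The aqueous base may open the chromone at C2.
- Fallback: a symmetrical allyl group removes the regiochemical question. From 14, threefold coupling with allylboronic acid pinacol ester (PdCl2(dppf)·CH2Cl2, Cs2CO3, dioxane/H2O) or with allyltributylstannane should give 3-[2-methoxy-4-(methoxymethoxy)-3-(prop-2-enyl)phenyl]-5,7-bis(methoxymethoxy)-6,8-bis(prop-2-enyl)chromen-4-one F4. Cross-metathesis with excess 2-methyl-2-butene and second-generation Grubbs catalyst in CH2Cl2 at 40 °C converts each allyl group into a prenyl group. The fallback rejoins the route at 16.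

**Step 11.**
- Risk: the freed phenols may add to the neighbouring prenyl alkenes under the acid, closing 2,2-dimethylchroman rings, or the alkenes may be hydrated before the last methoxymethyl group has left.
- Fallback: the acid step is moved ahead of the prenyl groups. From 14, the triallyl compound F4 is prepared as in the fallback to step 10. Its methoxymethyl groups are removed with HCl in methanol at a stage where the terminal alkenes are far less prone to cationic cyclisation, giving 5,7-dihydroxy-3-[4-hydroxy-2-methoxy-3-(prop-2-enyl)phenyl]-6,8-bis(prop-2-enyl)chromen-4-one F5. Cross-metathesis of the free triphenol with 2-methyl-2-butene and second-generation Grubbs catalyst then gives the target under neutral conditions. The fallback rejoins the route at 17.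

**Step 6.**
- Risk: the ketone of 4 is flanked by two ortho substituents that are buttressed by bromine, so the condensation may be slow. Cannizzaro consumption of 9 or closure of the chalcone to a flavanone could then compete.
- Fallback: condensation and bromination are exchanged. The unbrominated acetophenone 3 is condensed with 9 under the same Claisen–Schmidt conditions to give (E)-1-[2,4-bis(benzyloxy)-6-hydroxyphenyl]-3-[4-(benzyloxy)-3-bromo-2-methoxyphenyl]prop-2-en-1-one F6. Its phloroglucinol-type ring A, by far the most electron-rich site, is then dibrominated with NBS (2 equiv) at 0 °C. The fallback rejoins the route at 10.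

## Further compounds

F1 | step 7 | (E)-1-[2,4-bis(benzyloxy)-3,5-dibromo-6-(methoxymethoxy)phenyl]-3-[4-(benzyloxy)-3-bromo-2-methoxyphenyl]prop-2-en-1-one | O=C(/C=C/c1ccc(OCc2ccccc2)c(Br)c1OC)c1c(OCOC)c(Br)c(OCc2ccccc2)c(Br)c1OCc1ccccc1
F2 | step 7 | [2,4-bis(benzyloxy)-3,5-dibromo-6-(methoxymethoxy)phenyl][(2S,3R)-3-[4-(benzyloxy)-3-bromo-2-methoxyphenyl]oxiran-2-yl]methanone (trans, racemic) | O=C([C@H]1O[C@@H]1c1ccc(OCc2ccccc2)c(Br)c1OC)c1c(OCOC)c(Br)c(OCc2ccccc2)c(Br)c1OCc1ccccc1
F3 | step 7 | 2-[4-(benzyloxy)-3-bromo-2-methoxyphenyl]-3-[2,4-bis(benzyloxy)-3,5-dibromo-6-(methoxymethoxy)phenyl]-3-oxopropanal (racemic) | O=CC(C(=O)c1c(OCOC)c(Br)c(OCc2ccccc2)c(Br)c1OCc1ccccc1)c1ccc(OCc2ccccc2)c(Br)c1OC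
F4 | step 10 | 3-[2-methoxy-4-(methoxymethoxy)-3-(prop-2-enyl)phenyl]-5,7-bis(methoxymethoxy)-6,8-bis(prop-2-enyl)chromen-4-one | COCOc1ccc(-c2coc3c(CC=C)c(OCOC)c(CC=C)c(OCOC)c3c2=O)c(OC)c1CC=C
F5 | step 11 | 5,7-dihydroxy-3-[4-hydroxy-2-methoxy-3-(prop-2-enyl)phenyl]-6,8-bis(prop-2-enyl)chromen-4-one | COc1c(-c2coc3c(CC=C)c(O)c(CC=C)c(O)c3c2=O)ccc(O)c1CC=C
F6 | step 6 | (E)-1-[2,4-bis(benzyloxy)-6-hydroxyphenyl]-3-[4-(benzyloxy)-3-bromo-2-methoxyphenyl]prop-2-en-1-one | O=C(/C=C/c1ccc(OCc2ccccc2)c(Br)c1OC)c1c(O)cc(OCc2ccccc2)cc1OCc1ccccc1
A1 | alternative 1 | (E)-3-methoxy-2-[2-methoxy-4-(methoxymethoxy)-3-(3-methylbut-2-enyl)phenyl]-1-[2,4,6-tris(methoxymethoxy)-3,5-bis(3-methylbut-2-enyl)phenyl]prop-2-en-1-one | CO/C=C(/C(=O)c1c(OCOC)c(CC=C(C)C)c(OCOC)c(CC=C(C)C)c1OCOC)c1ccc(OCOC)c(CC=C(C)C)c1OC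
A2 | alternative 1 | 2-iodo-1,3,5-tris(methoxymethoxy)-4,6-bis(3-methylbut-2-enyl)benzene | COCOc1c(I)c(OCOC)c(CC=C(C)C)c(OCOC)c1CC=C(C)C
A3 | alternative 1 | 2-[(Z)-2-methoxy-1-[2-methoxy-4-(methoxymethoxy)-3-(3-methylbut-2-enyl)phenyl]ethenyl]-4,4,5,5-tetramethyl-1,3,2-dioxaborolane | CO/C=C(/B1OC(C)(C)C(C)(C)O1)c1ccc(OCOC)c(CC=C(C)C)c1OC
A4 | alternative 2 | 5-(methoxymethoxy)-2,4-bis(3-methylbut-2-enyl)-3-(triisopropylsilyloxy)phenol | Oc1cc(OCOC)c(CC=C(C)C)c(O[Si](C(C)C)(C(C)C)C(C)C)c1CC=C(C)C
A5 | alternative 2 | 3-(methoxymethoxy)-2-(3-methylbut-2-enyl)cyclobut-2-en-1-one | COCOC1=C(CC=C(C)C)C(=O)C1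
A6 | alternative 2 | triisopropyl[(5-methylhex-4-en-1-yn-1-yl)oxy]silane | CC(C)=CCC#CO[Si](C(C)C)(C(C)C)C(C)C
A7 | alternative 3 | 3-[4-hydroxy-2-methoxy-3-(3-methylbut-2-enyl)phenyl]-5,7-bis(methoxymethoxy)-6,8-bis(3-methylbut-2-enyl)chromen-4-one | COc1c(-c2coc3c(CC=C(C)C)c(OCOC)c(CC=C(C)C)c(OCOC)c3c2=O)ccc(O)c1CC=C(C)C
A8 | alternative 3 | 2-[5,7-bis(methoxymethoxy)-6,8-bis(3-methylbut-2-enyl)-4-oxochromen-3-yl]cyclobut-2-en-1-one | O=C1CC=C1c1coc2c(CC=C(C)C)c(OCOC)c(CC=C(C)C)c(OCOC)c2c1=O
A9 | alternative 3 | 1-methoxy-5-methylhex-4-en-1-yne | COC#CCC=C(C)C
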